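The bicyclic core is traced back to a monocyclic ring A. The ten carbons C1–C10 form a perimeter that the target spans with only two bonds, C7–C8 and C5–C10, and C10 sits next to the tetrasubstituted C8=C9 olefin. The precursor is a ring-A cyclohexanol with a vinyl group (C6–C7) at C5 and, trans to it, an E-alkenyl group (C9=C8) at quaternary C10. An anionic oxy-Cope shift expands the ring (C7–C8 formed, C5–C10 broken). The E-cyclodecenone then re-closes C5–C10 across the ring in an acid-triggered carbonyl-ene step. One operation thus builds rings A and B, C5, C10 and the 8(9)-olefin. The C5 hydroxyl later delivers H-5 and O-6.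

Key step: step 14

Numbering: labdane numbering (C1–C20) is used from compound 3 on, and α/β refer to the faces of the final decalin (C20 is β).
Assumption: a commercial ketoreductase panel is taken to contain an enzyme that gives the (2S,3R) isomer 3; the fallback to step 2 does not depend on this.
Remark on protection: in the reactive chair of 20, O-3 is syn-axial to O-5, so a silyl ether there could migrate to the alkoxide. MOM ethers cannot migrate. A cyclic 3,19-acetal cannot be kept because O-3 and C19 are then antiperiplanar.
Remark on geometry: the E-alkenyl group puts C17 equatorial and H-8 axial (β) in the macrocycle, on the face away from O-5. The closure is therefore run stepwise under acid and not thermally.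

Step 1
Reactants: 1 2-methylcyclohexane-1,3-dione
Product: 2 2-(hydroxymethyl)-2-methylcyclohexane-1,3-dione
Conditions: 37% aq. CH2O (3 equiv), H2O/THF, 25 °C
Reagents that add atoms: formaldehyde C=O
Why: Aldol-type hydroxymethylation at C4, the only nucleophilic carbon of the vinylogous acid, gives a prochiral dione that cannot dehydrate and carries C19.

Step 2
Reactants: 2 2-(hydroxymethyl)-2-methylcyclohexane-1,3-dione
Product: 3 (2S,3R)-3-hydroxy-2-(hydroxymethyl)-2-methylcyclohexan-1-one
Conditions: anti-Prelog ketoreductase, NADP+ (cat.), i-PrOH, phosphate buffer pH 6.5, 30 °C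
Reagents that add atoms: none
Why: In this enzymatic desymmetrising mono-reduction of a prochiral 2,2-disubstituted cyclohexane-1,3-dione the enzyme pocket selects one enantiotopic carbonyl and one of its faces, which should fix C3 (R) and C4 (S) in one event with O-3 trans to the CH2OH group.

Step 3
Reactants: 3 (2S,3R)-3-hydroxy-2-(hydroxymethyl)-2-methylcyclohexan-1-one
Product: 4 trans-fused 3,19-acetonide ketone
Conditions: Me2C(OMe)2, PPTS (cat.), CH2Cl2, 25 °C
Reagents that add atoms: 2,2-dimethoxypropane COC(C)(C)OC
Why: In this acid-catalysed acetonide formation the trans pair O-3/C19 can be bridged only when both are equatorial, so a rigid trans-fused bicycle with the C18 methyl axial on the α face results.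

Step 4
Reactants: 5 but-2-yn-1-ol
Product: 6 (E)-2-(tributylstannyl)but-2-en-1-ol
Conditions: Bu3SnH, PdCl2(PPh3)2 (2 mol %), THF, 0→25 °C
Reagents that add atoms: tributyltin hydride CCCC[SnH](CCCC)CCCC
Why: Palladium-catalysed syn-hydrostannation places tin mainly on the carbon next to the carbinol and cis to the new hydrogen, so tin is trans to the methyl group, and the distal regioisomer is removed by chromatography.

Step 5
Reactants: 6 (E)-2-(tributylstannyl)but-2-en-1-ol
Product: 7 (E)-2-bromobut-2-en-1-ol
Conditions: Br2 (1.0 equiv), CH2Cl2, −78 °C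
Reagents that add atoms: bromine BrBr
Why: Bromodestannylation is an ipso substitution at the C–Sn bond that proceeds with retention of the olefin geometry.

Step 6
Reactants: 7 (E)-2-bromobut-2-en-1-ol
Product: 8 (E)-1,2-dibromobut-2-ene
Conditions: CBr4, PPh3, CH2Cl2, 0 °C
Reagents that add atoms: carbon tetrabromide BrC(Br)(Br)Br
Why: The Appel reaction converts the primary allylic alcohol into the bromide under neutral conditions that leave the vinylic bromide and its geometry untouched.

Step 7
Reactants: 8 (E)-1,2-dibromobut-2-ene; 9 pentane-2,4-dione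
Product: 11 (E)-5-bromohept-5-en-2-one, via alkylated diketone 10 (not isolated)
Conditions: K2CO3, EtOH, reflux
Reagents that add atoms: none
Why: SN2 alkylation of the diketone anion at the allylic bromide is followed in the same pot by retro-Claisen deacetylation, and the vinylic bromide survives because its hydrogen is cis to bromine and the base is weak.

Step 8
Reactants: 11 (E)-5-bromohept-5-en-2-one
Product: 12 2-[(E)-3-bromopent-3-enyl]-2-methyl-1,3-dioxolane
Conditions: HOCH2CH2OH, PPTS (cat.), toluene, Dean–Stark
Reagents that add atoms: ethylene glycol OCCO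
Why: Standard ketalisation with removal of water masks the C13 ketone against the strong bases and nucleophiles of steps 9–14.

Step 9
Reactants: 4 trans-fused 3,19-acetonide ketone; 12 2-[(E)-3-bromopent-3-enyl]-2-methyl-1,3-dioxolane
Product: 14 10-alkenyl ketone (C10 epimers), via lithium enolate 13 (not isolated)
Conditions: LiN(SiMe3)2 (2.3 equiv), THF, 0 °C; then 12, Pd(OAc)2 (5 mol %), P(t-Bu)3·HBF4 (10 mol %), toluene, 60 °C
Reagents that add atoms: none
Why: In this palladium-catalysed α-alkenylation of a ketone enolate only C10 can enolise because C4 is quaternary, oxidative addition and reductive elimination keep the E geometry, the more acidic product rests as its enolate so that no second coupling occurs, and the C10 configuration is erased in step 10.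

Step 10
Reactants: 14 10-alkenyl ketone (C10 epimers)
Product: 16 10β-methyl-10α-alkenyl ketone, via potassium dienolate 15 (not isolated)
Conditions: KN(SiMe3)2 (1.2 equiv), THF, −78 °C; MeI, −78→0 °C
Reagents that add atoms: iodomethane CI
Why: The extended enolate is alkylated at its α-carbon, and because the locked bicycle holds the C18 methyl axial on the α face in a 1,3 relation to C10, MeI should enter from the β face, making C20 β and the alkenyl group α.

Step 11
Reactants: 16 10β-methyl-10α-alkenyl ketone; 17 vinylmagnesium bromide
Product: 18 5β-vinyl-5α-ol acetonide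
Conditions: CeCl3 (anhydrous), CH2=CHMgBr, THF, −78→0 °C
Reagents that add atoms: none
Why: In this 1,2-addition of a non-basic organocerium reagent to a non-enolisable, doubly neopentyl ketone the axial C18 methyl and the axial alkenyl group close the α face of the locked chair, so vinyl should arrive axially from the β face and O-5 becomes α, trans-disposing the two alkenyl groups.

Step 12
Reactants: 18 5β-vinyl-5α-ol acetonide
Product: 19 3α,5α,19-triol
Conditions: HOCH2CH2OH (10 equiv), PPTS (0.2 equiv), THF, 40 °C
Reagents that add atoms: none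
Why: Acid-catalysed transketalisation hands the acetone unit of the strained ketone-derived 1,3-dioxane over to glycol, while exchange at the side-chain dioxolane is degenerate and PPTS is too weak to ionise the tertiary allylic alcohol.

Step 13
Reactants: 19 3α,5α,19-triol
Product: 20 3,19-bis-MOM trans-1,2-dialkenylcyclohexanol
Conditions: MOMCl, i-Pr2NEt, NaI (cat.), CH2Cl2, 40 °C
Reagents that add atoms: chloromethyl methyl ether COCCl
Why: O-Alkylation under amine base reaches the primary and the secondary hydroxyl but not the tertiary one between two quaternary carbons, and it frees ring A to flip into the chair with both alkenyl groups equatorial.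

Step 14
Reactants: 20 3,19-bis-MOM trans-1,2-dialkenylcyclohexanol
Product: 24 5α-hydroxy-8(9)-ene decalin, via potassium alkoxide 21 (not isolated), via potassium enolate 22 (not isolated), via E-cyclodecenone 23 (not isolated)
Conditions: KH (1.3 equiv), 18-crown-6 (1.3 equiv), THF, 0→40 °C; CF3CO2H (2 equiv), −78→0 °C
Reagents that add atoms: none
Why: Proposed new method: from the chair with both alkenyl groups equatorial the naked alkoxide 21 can reach only the chair [3,3] array, so C7–C8 forms while C5–C10 breaks (six- to ten-membered ring expansion) and enolate 22 results with an E C9=C10 bond, an equatorial C17 methyl and an axial H-8, both consequences of the E-alkenyl terminus. Protonation at C6 gives 23 with C5=O still lying over the face of C10 that it left, and because axial H-8 points away from the carbonyl oxygen the closure is run as an acid-triggered stepwise carbonyl-ene (Prins-type) event in which C10 attacks the protonated carbonyl and the tertiary C9 cation loses the antiperiplanar H-8 to trifluoroacetate. The closest known chemistry is the tandem oxy-Cope/transannular carbonyl-ene reaction of 1,2-divinylcyclohexanols to decalinols together with the acid-induced chair-chair cyclisation of germacrane-type E-cyclodecenes, neither of which has been tried with fully substituted carbons on both sides of the carbinol. One bond closes both rings, ring A in a 6-exo mode with respect to both π bonds and ring B in a 6-endo mode with respect to C9=C10 and a 6-exo mode with respect to C=O. C5 (O α) and C10 (C20 β) are set by the planar chirality of the tetrasubstituted E-olefin, which cannot turn through the ring, read through a trans-decalin-like chair-chair transition state. The step needs 6/6 rather than 5/7 closure and loss of H-8 rather than H-11, which should be secured because C5 is held over C10, H-8 is already aligned with the empty orbital, and a 9(11)-olefin would force C12 into the olefin plane against equatorial C17 or against C1.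

Step 15
Reactants: 24 5α-hydroxy-8(9)-ene decalin
Product: 25 5(6),8(9)-diene
Conditions: SOCl2, pyridine, 0 °C
Reagents that add atoms: none
Why: In this E2-type dehydration through the chlorosulfite C4 and C10 carry no hydrogen, so only the 5(6)-olefin can form, and the axial 5α leaving group is antiperiplanar to axial H-6β, which avoids a C5 cation and methyl shifts.

Step 16
Reactants: 25 5(6),8(9)-diene
Product: 27 5α-H 6α-alcohol, via 6α-alkylborane 26 (not isolated)
Conditions: BH3·SMe2, THF, 0→25 °C; then 3 M NaOH, 30% H2O2, 0 °C
Reagents that add atoms: hydrogen peroxide OO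
Why: In this hydroboration–oxidation BH3 adds syn to the trisubstituted olefin with boron on C6 and from the α face, because axial C19 and C20 shield the β face, which sets H-5α (trans fusion), while the tetrasubstituted 8(9)-olefin beside quaternary C10 should react more slowly.

Step 17
Reactants: 27 5α-H 6α-alcohol
Product: 28 6-ketone
Conditions: Dess–Martin periodinane, NaHCO3, CH2Cl2, 0→25 °C
Reagents that add atoms: none
Why: Buffered periodinane oxidation of the secondary alcohol is neutral enough to leave the acetals, C5 and the β,γ-placed 8(9)-olefin unchanged.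

Step 18
Reactants: 28 6-ketone
Product: 29 6β-alcohol
Conditions: NaBH4, MeOH/THF, 0 °C
Reagents that add atoms: none
Why: This hydride reduction follows steric approach control, since axial C19 and C20 block the β face of the C6 carbonyl and hydride should come from the α face to give the axial 6β-alcohol.

Step 19
Reactants: 29 6β-alcohol
Product: 30 13-methyl ketone
Conditions: AcOH/THF/H2O (3:1:1), 40 °C
Reagents that add atoms: water O
Why: Mild acetal hydrolysis cleaves the ketone-derived dioxolane far faster than the formaldehyde-derived MOM acetals.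

Step 20
Reactants: 30 13-methyl ketone
Product: 31 ethyl (13E)-enoate
Conditions: (EtO)2P(O)CH2CO2Et, NaH (3 equiv each), THF, 0→50 °C
Reagents that add atoms: triethyl phosphonoacetate CCOC(=O)CP(=O)(OCC)OCC
Why: In this Horner–Wadsworth–Emmons olefination of the unhindered methyl ketone reversible addition places the larger C12 chain trans to the ester, so the E-enoate should predominate, the Z isomer is removed by chromatography and the extra base covers the free 6-OH.

Step 21
Reactants: 31 ethyl (13E)-enoate
Product: 32 3α,6β,19-triol ethyl ester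
Conditions: conc. HCl (cat.), EtOH, 50 °C
Reagents that add atoms: none
Why: Acid-catalysed acetal exchange transfers both MOM groups to ethanol, the ethyl ester is degenerate in this solvent and the tetrasubstituted olefin is already in its most stable position.

Step 22
Reactants: 32 3α,6β,19-triol ethyl ester
Product: 33 target acid CNP0246116.2
Conditions: LiOH, THF/EtOH/H2O, 50 °C; then 1 M HCl to pH 3
Reagents that add atoms: lithium hydroxide [Li+].[OH-]
Why: Saponification of the β,β-disubstituted enoate touches no stereocentre and does not move either olefin.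

Compound list
1 | 2-methylcyclohexane-1,3-dione | CC1C(=O)CCCC1=O | starting material
2 | 2-(hydroxymethyl)-2-methylcyclohexane-1,3-dione | CC1(CO)C(=O)CCCC1=O | intermediate
3 | (2S,3R)-3-hydroxy-2-(hydroxymethyl)-2-methylcyclohexan-1-one (O-3 trans to CH2OH) | O=C1[C@@](C)(CO)[C@H](O)CCC1 | intermediate
4 | (4aS,8aR)-2,2,4a-trimethylhexahydro-4H-1,3-benzodioxin-5-one (trans-fused 3,19-acetonide, C5 ketone) | O=C1[C@@](C)(COC(C)(C)O2)[C@H]2CCC1 | intermediate
5 | but-2-yn-1-ol | CC#CCO | starting material
6 | (E)-2-(tributylstannyl)but-2-en-1-ol | C/C=C(/[Sn](CCCC)(CCCC)CCCC)CO | intermediate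
7 | (E)-2-bromobut-2-en-1-ol | C/C=C(/Br)CO | intermediate
8 | (E)-1,2-dibromobut-2-ene | C/C=C(/Br)CBr | intermediate
9 | pentane-2,4-dione | CC(=O)CC(C)=O | starting material
10 | 3-[(E)-2-bromobut-2-enyl]pentane-2,4-dione | C/C=C(/Br)CC(C(C)=O)C(C)=O | intermediate
11 | (E)-5-bromohept-5-en-2-one | C/C=C(/Br)CCC(C)=O | intermediate
12 | 2-[(E)-3-bromopent-3-enyl]-2-methyl-1,3-dioxolane (Br trans to CH3) | C/C=C(/Br)CCC1(C)OCCO1 | intermediate
13 | lithium C5(10)-enolate of 4 | [Li+].[O-]C=1[C@@](C)(COC(C)(C)O2)[C@H]2CCC=1 | intermediate
14 | acetonide ketone with the E-alkenyl group at C10 (C10 unassigned) | O=C1[C@@](C)(COC(C)(C)O2)[C@H]2CCC1/C(CCC3(C)OCCO3)=C/C | intermediate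
15 | potassium dienolate of 14 | [K+].[O-]C=1[C@@](C)(COC(C)(C)O2)[C@H]2CCC=1/C(CCC3(C)OCCO3)=C/C | intermediate
16 | acetonide ketone with quaternary C10 (C20 β, E-alkenyl α) | O=C1[C@@](C)(COC(C)(C)O2)[C@H]2CC[C@]1(C)/C(CCC3(C)OCCO3)=C/C | intermediate
17 | vinylmagnesium bromide | C=C[Mg]Br | starting material
18 | 5β-vinyl-5α-hydroxy acetonide (vinyl and alkenyl trans) | C=C[C@@]1(O)[C@@](C)(COC(C)(C)O2)[C@H]2CC[C@]1(C)/C(CCC3(C)OCCO3)=C/C | intermediate
19 | 3α,5α,19-triol | C=C[C@@]1(O)[C@@](C)(CO)[C@H](O)CC[C@]1(C)/C(CCC2(C)OCCO2)=C/C | intermediate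
20 | 3,19-bis-MOM trans-1,2-dialkenylcyclohexanol (key-step precursor) | C=C[C@@]1(O)[C@@](C)(COCOC)[C@H](OCOC)CC[C@]1(C)/C(CCC2(C)OCCO2)=C/C | intermediate
21 | potassium alkoxide of 20 | [K+].C=C[C@@]1([O-])[C@@](C)(COCOC)[C@H](OCOC)CC[C@]1(C)/C(CCC2(C)OCCO2)=C/C | intermediate
22 | potassium C5(6)-enolate of the ten-membered ring (9E, 8α-methyl) | [K+].[O-]/C1=C\C[C@@H](C)/C(CCC2(C)OCCO2)=C(\C)CC[C@@H](OCOC)[C@]1(C)COCOC | intermediate
23 | (9E)-cyclodec-9(10)-en-5-one, 8α-methyl, 8β-H | O=C1CC[C@@H](C)/C(CCC2(C)OCCO2)=C(\C)CC[C@@H](OCOC)[C@]1(C)COCOC | intermediate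
24 | decalin-5α-ol with 8(9)-olefin, 10β-methyl, ketal side chain, 3α,19-bis-MOM (key-step product) | CC1=C(CCC3(C)OCCO3)[C@@]2(C)CC[C@@H](OCOC)[C@](C)(COCOC)[C@]2(O)CC1 | intermediate
25 | 5(6),8(9)-diene | CC1=C(CCC3(C)OCCO3)[C@@]2(C)CC[C@@H](OCOC)[C@](C)(COCOC)C2=CC1 | intermediate
26 | 5α-H 6α-boryl compound (RBH2) | CC1=C(CCC3(C)OCCO3)[C@@]2(C)CC[C@@H](OCOC)[C@](C)(COCOC)[C@@H]2[C@@H](B)C1 | intermediate
27 | 5α-H 6α-alcohol | CC1=C(CCC3(C)OCCO3)[C@@]2(C)CC[C@@H](OCOC)[C@](C)(COCOC)[C@@H]2[C@@H](O)C1 | intermediate
28 | 5α-H 6-ketone | CC1=C(CCC3(C)OCCO3)[C@@]2(C)CC[C@@H](OCOC)[C@](C)(COCOC)[C@@H]2C(=O)C1 | intermediate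
29 | 6β-alcohol | CC1=C(CCC3(C)OCCO3)[C@@]2(C)CC[C@@H](OCOC)[C@](C)(COCOC)[C@@H]2[C@H](O)C1 | intermediate
30 | 6β-hydroxy 13-methyl ketone | CC1=C(CCC(C)=O)[C@@]2(C)CC[C@@H](OCOC)[C@](C)(COCOC)[C@@H]2[C@H](O)C1 | intermediate
31 | ethyl (13E)-enoate, bis-MOM | CC1=C(CC/C(C)=C/C(=O)OCC)[C@@]2(C)CC[C@@H](OCOC)[C@](C)(COCOC)[C@@H]2[C@H](O)C1 | intermediate
32 | ethyl 3α,6β,19-trihydroxylabda-8(9),13E-dien-15-oate | CC1=C(CC/C(C)=C/C(=O)OCC)[C@@]2(C)CC[C@@H](O)[C@](C)(CO)[C@@H]2[C@H](O)C1 | intermediate
33 | 3α,6β,19-trihydroxylabda-8(9),13E-dien-15-oic acid (CNP0246116.2) | CC1=C(CC/C(C)=C/C(=O)O)[C@@]2(C)CC[C@@H](O)[C@](C)(CO)[C@@H]2[C@H](O)C1 | target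

Total step count: 22. Longest linear sequence: 19 steps (5 to 33, steps 4–22). The ring-A branch (1 to 33) has 17 steps.

Steps most likely to fail

1. Step 14 (Proposed new method).
- What may go wrong: the chair with both alkenyl groups equatorial may be too poorly populated. The crowded alkoxide may fragment heterolytically instead of rearranging in concert. C5 may close onto C9 (5/7 mode). The C9 cation may lose a proton from C11 or undergo a hydride shift.
- Fallback by known chemistry, from 16 back to 24: 3-methylbut-3-enyllithium with CeCl3 replaces the vinyl reagent and should add from the β face to give the homomethallyl carbinol acetonide F1. Glycol with PPTS then gives the homomethallyl triol F2, and MOMCl with i-Pr2NEt gives the homomethallyl bis-MOM ether F3. Ring-closing metathesis follows (second-generation Hoveyda–Grubbs catalyst, toluene, 100 °C). It joins the 1,1-disubstituted olefin to the C9=C8 olefin and forms the tetrasubstituted C8=C9 bond of ring B directly, which returns to the route at 24.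

2. Step 9.
- What may go wrong: oxidative addition or reductive elimination may be slow between a hindered bromide and a hindered enolate. Bromide 12 may be dehydrobrominated by the base. The product olefin may drift into conjugation.
- Fallback, from 4 (and 12) back to 16: dehydrogenation (IBX, DMSO, 70 °C) gives the C1(10)-enone F4, and iodination (I2, pyridine) gives the α-iodoenone F5. Bromide 12 is converted into the alkenyl pinacol boronate F6 (B2pin2, PdCl2(dppf), KOPh). A Suzuki coupling of F5 and F6 (PdCl2(dppf), Cs2CO3, aqueous DMF) joins two sp2 carbons with retention of geometry to give the 10-alkenyl enone F7. Conjugate reduction with LiBH(s-Bu)3 generates the lithium dienolate F8. This is methylated in the flask with MeI from the β face and returns to the route at 16.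

3. Step 2.
- What may go wrong: no enzyme may deliver hydride to the required carbonyl face. The second carbonyl may be over-reduced. Formaldehyde may be lost from 2 by retro-aldol cleavage in the buffer.
- Fallback, from 2 back to 3: hydroxyl-directed reduction with Me4NBH(OAc)3 (AcOH/MeCN, −20 °C) delivers hydride internally from boron bound to the CH2OH oxygen. It should give the same trans diol as a racemate, that is 3 together with its enantiomer ent-3 F9. Esterification of the primary hydroxyl with (S)-methoxy(phenyl)acetic acid (DCC, DMAP) gives the ester of 3 F10 and the ester of ent-3 F11, which are separated by chromatography or crystallisation. K2CO3 in MeOH on F10 returns to the route at 3. The unwanted series can be hydrolysed and oxidised back to prochiral 2.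

Further compounds
F1 | step 14 | 5β-(3-methylbut-3-enyl)-5α-ol acetonide | C=C(C)CC[C@@]1(O)[C@@](C)(COC(C)(C)O2)[C@H]2CC[C@]1(C)/C(CCC3(C)OCCO3)=C/C
F2 | step 14 | 5β-(3-methylbut-3-enyl)-3α,5α,19-triol | C=C(C)CC[C@@]1(O)[C@@](C)(CO)[C@H](O)CC[C@]1(C)/C(CCC2(C)OCCO2)=C/C
F3 | step 14 | 5β-(3-methylbut-3-enyl) 3,19-bis-MOM ether | C=C(C)CC[C@@]1(O)[C@@](C)(COCOC)[C@H](OCOC)CC[C@]1(C)/C(CCC2(C)OCCO2)=C/C
F4 | step 9 | acetonide C1(10)-en-5-one | O=C1[C@@](C)(COC(C)(C)O2)[C@H]2CC=C1
F5 | step 9 | 10-iodo C1(10)-en-5-one | O=C1[C@@](C)(COC(C)(C)O2)[C@H]2CC=C1I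
F6 | step 9 | (Z)-alkenyl pinacol boronate from 12 | C/C=C(/B1OC(C)(C)C(C)(C)O1)CCC2(C)OCCO2
F7 | step 9 | 10-alkenyl C1(10)-en-5-one | O=C1[C@@](C)(COC(C)(C)O2)[C@H]2CC=C1/C(CCC3(C)OCCO3)=C/C
F8 | step 9 | lithium dienolate (lithium analogue of 15) | [Li+].[O-]C=1[C@@](C)(COC(C)(C)O2)[C@H]2CCC=1/C(CCC3(C)OCCO3)=C/C
F9 | step 2 | (2R,3S)-3-hydroxy-2-(hydroxymethyl)-2-methylcyclohexan-1-one (ent-3) | O=C1[C@](C)(CO)[C@@H](O)CCC1
F10 | step 2 | (S)-methoxy(phenyl)acetate of 3 at O-19 | O=C1[C@@](C)(COC(=O)[C@@H](OC)c2ccccc2)[C@H](O)CCC1
F11 | step 2 | (S)-methoxy(phenyl)acetate of ent-3 at O-19 | O=C1[C@](C)(COC(=O)[C@@H](OC)c2ccccc2)[C@@H](O)CCC1
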